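The oxane ring of the target carries a 1,3-pattern: a tertiary hydroxyl on C3, methylene C4 and brominated C5. This aldol-type O–C3–C4–C5 array is disconnected at C4–C5 through a temporary 4,5-dihydroisoxazole. A tartrate-controlled nitrile oxide cycloaddition unites an allylic alcohol carrying the finished bromochlorocyclohexane (from (S)-limonene) with a C5–C6 nitrile oxide. It closes the five-membered ring by the C4–C5 and C3–O bonds and fixes C3 in one operation. N–O cleavage unveils a β-hydroxy ketone; oxidative lactonisation, conversion of the ketone into a vinyl bromide, hydrogen-atom-transfer hydrogenation (equatorial C5–Br) and lactone methylenation complete the target.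

Key step: step 8

Remark on locants: O1 and C2–C6 below are the oxane ring atoms of the target (C2 bears the methylidene, C3 the hydroxyl, C5 the bromine, C6 the two methyl groups).

Step 1
Reactants: 1 (S)-(−)-limonene
Product: 3 cis-limonene 1,2-oxide [(1S,2R,4S) in p-menthane numbering], via epoxide mixture 2 (not isolated)
Conditions: mCPBA, NaHCO3, CH2Cl2, 0 °C; then pyrrolidine, H2O, 100 °C, recovery of the unreacted cis epoxide
Reagents that add atoms: m-chloroperbenzoic acid, O=C(OO)c1cccc(Cl)c1
Why: Prilezhaev epoxidation takes the more electron-rich ring alkene, and the kinetic separation follows the Fürst–Plattner rule, since only the trans epoxide can be opened by the amine at its secondary carbon in a trans-diaxial way, so the cis epoxide (oxygen anti to the isopropenyl group) should be recovered.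

Step 2
Reactants: 3 cis-limonene 1,2-oxide
Product: 4 (1R,2R,5S)-2-bromo-2-methyl-5-(prop-1-en-2-yl)cyclohexan-1-ol
Conditions: HBr (33% in AcOH, 1.05 equiv), Et2O, −40 °C
Reagents that add atoms: hydrogen bromide, Br
Why: Acid-mediated epoxide opening in which the Markovnikov and trans-diaxial (Fürst–Plattner) preferences coincide, so bromide should enter the tertiary carbon with inversion and give the trans-diaxial tertiary bromide/secondary alcohol before HBr adds to the isopropenyl group.

Step 3
Reactants: 4 (1R,2R,5S)-2-bromo-2-methyl-5-(prop-1-en-2-yl)cyclohexan-1-ol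
Product: 5 (1S,2S,4S)-2-bromo-1-chloro-1-methyl-4-(prop-1-en-2-yl)cyclohexane
Conditions: PPh3, N-chlorosuccinimide, CH2Cl2, 0 °C
Reagents that add atoms: N-chlorosuccinimide, O=C1CCC(=O)N1Cl
Why: Appel-type deoxychlorination with neighbouring-group participation: the antiperiplanar axial bromine displaces the oxyphosphonium group to give a bromonium ion on the face syn to the isopropenyl group, which chloride should open at the tertiary carbon (Markovnikov) with inversion, so a net 1,2-bromine shift sets both halogen stereocenters as the trans-diequatorial bromochloride.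

Step 4
Reactants: 5 (1S,2S,4S)-2-bromo-1-chloro-1-methyl-4-(prop-1-en-2-yl)cyclohexane
Product: 6 2-[(1S,3S,4S)-3-bromo-4-chloro-4-methylcyclohexyl]prop-2-en-1-ol
Conditions: SeO2 (cat.), t-BuOOH, salicylic acid (cat.), CH2Cl2, rt
Reagents that add atoms: selenium dioxide, O=[Se]=O; tert-butyl hydroperoxide, CC(C)(C)OO
Why: Riley allylic oxidation (ene reaction, then [2,3]-sigmatropic shift) of the 1,1-disubstituted alkene should hydroxylate the allylic methyl group in preference to the tertiary ring C–H and leave the saturated dihalide untouched.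

Step 5
Reactants: 7 2-methylbut-3-en-2-ol
Product: 8 triethyl[(2-methylbut-3-en-2-yl)oxy]silane
Conditions: Et3SiOTf, 2,6-lutidine, CH2Cl2, 0 °C
Reagents that add atoms: triethylsilyl trifluoromethanesulfonate, CC[Si](CC)(CC)OS(=O)(=O)C(F)(F)F
Why: Silylation with the silyl triflate, which is reactive enough for a tertiary carbinol.

Step 6
Reactants: 8 triethyl[(2-methylbut-3-en-2-yl)oxy]silane
Product: 10 (E)-2-methyl-2-(triethylsilyloxy)propanal oxime, via aldehyde 9 (not isolated)
Conditions: O3, CH2Cl2, −78 °C; Me2S; then NH2OH·HCl, pyridine, EtOH, rt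
Reagents that add atoms: hydroxylamine hydrochloride, NO.Cl
Why: Ozonolysis with reductive work-up gives the non-enolisable α-silyloxy aldehyde, which condenses with hydroxylamine to the oxime.

Step 7
Reactants: 10 (E)-2-methyl-2-(triethylsilyloxy)propanal oxime
Product: 11 (Z)-N-hydroxy-2-methyl-2-(triethylsilyloxy)propanimidoyl chloride
Conditions: N-chlorosuccinimide, DMF, rt
Reagents that add atoms: N-chlorosuccinimide, O=C1CCC(=O)N1Cl
Why: Electrophilic chlorination of the aldoxime carbon gives the hydroximoyl chloride, the standard nitrile oxide precursor.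

Step 8
Reactants: 6 2-[(1S,3S,4S)-3-bromo-4-chloro-4-methylcyclohexyl]prop-2-en-1-ol; 11 (Z)-N-hydroxy-2-methyl-2-(triethylsilyloxy)propanimidoyl chloride
Product: 13 [(5S)-5-[(1S,3S,4S)-3-bromo-4-chloro-4-methylcyclohexyl]-3-[2-(triethylsilyloxy)propan-2-yl]-4,5-dihydro-1,2-oxazol-5-yl]methanol, via nitrile oxide 12 (not isolated)
Conditions: 6, Et2Zn, diisopropyl (R,R)-tartrate, 1,4-dioxane, CHCl3, 0 °C; then 11 and Et2Zn added slowly, 0 °C to rt
Reagents that add atoms: none
Why: Et2Zn converts 6 into its zinc alkoxide and dehydrochlorinates 11 to nitrile oxide 12; both are held on the complex formed from Et2Zn and the tartrate and combine in a concerted, suprafacial [3+2] cycloaddition. The closest known reaction type is the tartrate/zinc-mediated asymmetric nitrile oxide cycloaddition to allylic alcohols. The 4,5-dihydroisoxazole closes in one step as a five-membered ring by simultaneous formation of the C4–C5 bond (dipole carbon to the CH2 terminus) and the C3–O bond (dipole oxygen to the disubstituted alkene carbon). The new stereocenter, the quaternary carbinol carbon (oxane C3, ring C5 of the dihydroisoxazole, S), should be controlled by the (R,R)-tartrate, which exposes one face of the zinc-bound alkene; the cyclohexane stereocenters are remote and nearly symmetric about the attachment carbon, so reagent control decides. The step needs regioselectivity, secured by the 1,1-disubstitution of the alkene and alkoxide direction; face selectivity, secured by the tartrate; and chemoselectivity over dimerisation of 12, secured by its α-quaternary carbon and slow addition.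

Step 9
Reactants: 13 [(5S)-5-[(1S,3S,4S)-3-bromo-4-chloro-4-methylcyclohexyl]-3-[2-(triethylsilyloxy)propan-2-yl]-4,5-dihydro-1,2-oxazol-5-yl]methanol
Product: 15 (5S)-5-[(1S,3S,4S)-3-bromo-4-chloro-4-methylcyclohexyl]-2,5,6-trihydroxy-2-methylhexan-3-one, via silyl ether 14 (not isolated)
Conditions: Mo(CO)6, MeCN/H2O, 80 °C; then 1 M HCl, THF, rt
Reagents that add atoms: water, O
Why: Reductive N–O cleavage of the dihydroisoxazole by Mo(CO)6 gives a β-hydroxy imine that hydrolyses to the β-hydroxy ketone without touching the alkyl halides, and mild acid then removes the silyl ether, the carbinol stereocenter being untouched.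

Step 10
Reactants: 15 (5S)-5-[(1S,3S,4S)-3-bromo-4-chloro-4-methylcyclohexyl]-2,5,6-trihydroxy-2-methylhexan-3-one
Product: 17 (3S)-3-[(1S,3S,4S)-3-bromo-4-chloro-4-methylcyclohexyl]-3-hydroxy-6,6-dimethyloxane-2,5-dione, via lactol 16 (not isolated)
Conditions: TEMPO (cat.), PhI(OAc)2, CH2Cl2, rt
Reagents that add atoms: none
Why: TEMPO-mediated oxidative lactonisation: the primary alcohol is oxidised selectively to the aldehyde, the tertiary hydroxyl closes the six-membered lactol (helped by the gem-dimethyl group), and a second oxidation gives the lactone, which forms the O1–C2 bond of the oxane.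

Step 11
Reactants: 17 (3S)-3-[(1S,3S,4S)-3-bromo-4-chloro-4-methylcyclohexyl]-3-hydroxy-6,6-dimethyloxane-2,5-dione
Product: 18 (3S)-3-[(1S,3S,4S)-3-bromo-4-chloro-4-methylcyclohexyl]-6,6-dimethyl-3-(triethylsilyloxy)oxane-2,5-dione
Conditions: Et3SiOTf, 2,6-lutidine, CH2Cl2, −78 °C
Reagents that add atoms: triethylsilyl trifluoromethanesulfonate, CC[Si](CC)(CC)OS(=O)(=O)C(F)(F)F
Why: Silylation of the tertiary α-hydroxy lactone shields it from the halophosphonium reagent of the next step, and at −78 °C with a pyridine base the ketone should not be enolised.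

Step 12
Reactants: 18 (3S)-3-[(1S,3S,4S)-3-bromo-4-chloro-4-methylcyclohexyl]-6,6-dimethyl-3-(triethylsilyloxy)oxane-2,5-dione
Product: 19 (3R)-5-bromo-3-[(1S,3S,4S)-3-bromo-4-chloro-4-methylcyclohexyl]-6,6-dimethyl-3-(triethylsilyloxy)-3,6-dihydro-2H-pyran-2-one
Conditions: (PhO)3P, Br2, Et3N, CH2Cl2, −60 °C to reflux
Reagents that add atoms: bromine, BrBr
Why: Deoxygenative bromination of an enolisable ketone with the triphenyl phosphite–bromine adduct: the carbonyl oxygen is activated as an oxyphosphonium ion and loss of HBr toward C4, the only α-carbon bearing hydrogen, should give the C4=C5 vinyl bromide (the descriptor at C3 changes by priority only).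

Step 13
Reactants: 19 (3R)-5-bromo-3-[(1S,3S,4S)-3-bromo-4-chloro-4-methylcyclohexyl]-6,6-dimethyl-3-(triethylsilyloxy)-3,6-dihydro-2H-pyran-2-one
Product: 20 (3S,5R)-5-bromo-3-[(1S,3S,4S)-3-bromo-4-chloro-4-methylcyclohexyl]-6,6-dimethyl-3-(triethylsilyloxy)oxan-2-one
Conditions: Mn(dpm)3 (cat.), PhSiH3, t-BuOOH, i-PrOH, rt
Reagents that add atoms: none
Why: Mukaiyama-type hydrogen-atom-transfer hydrogenation: a manganese hydride delivers H• to C4 to give the α-bromo radical at C5, which should take the second hydrogen so that bromine ends equatorial, cis to the equatorial cyclohexyl group and trans to the axial silyloxy group (thermodynamic stereocontrol), while the C–Br and C–Cl bonds survive.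

Step 14
Reactants: 20 (3S,5R)-5-bromo-3-[(1S,3S,4S)-3-bromo-4-chloro-4-methylcyclohexyl]-6,6-dimethyl-3-(triethylsilyloxy)oxan-2-one
Product: 22 (3S,5R)-5-bromo-3-[(1S,3S,4S)-3-bromo-4-chloro-4-methylcyclohexyl]-6,6-dimethyl-2-methylideneoxan-3-ol, via silyl ether 21 (not isolated)
Conditions: Cp2TiMe2, toluene, 65 °C, dark; then Bu4NF/AcOH (1:1), THF, 0 °C
Reagents that add atoms: dimethyltitanocene Cp2TiMe2, [CH3-].[CH3-].[Ti+4].c1cc[cH-]c1.c1cc[cH-]c1
Why: Petasis methylenation converts the lactone carbonyl into the exocyclic enol ether (isomerisation into the ring is impossible because C3 is quaternary), and buffered fluoride removes the triethylsilyl group without acid that would hydrolyse the enol ether.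

Compound list

1 | (S)-(−)-limonene, (4S)-1-methyl-4-(prop-1-en-2-yl)cyclohex-1-ene | CC(=C)[C@H]1CCC(C)=CC1 | starting material
2 | (4S)-limonene 1,2-oxide, mixture of cis and trans epoxides | CC(=C)[C@H]1CCC2(C)OC2C1 | intermediate
3 | cis-limonene 1,2-oxide, (1S,2R,4S) in p-menthane numbering | CC(=C)[C@H]1CC[C@]2(C)O[C@@H]2C1 | intermediate
4 | (1R,2R,5S)-2-bromo-2-methyl-5-(prop-1-en-2-yl)cyclohexan-1-ol | CC(=C)[C@H]1CC[C@@](C)(Br)[C@H](O)C1 | intermediate
5 | (1S,2S,4S)-2-bromo-1-chloro-1-methyl-4-(prop-1-en-2-yl)cyclohexane | CC(=C)[C@H]1CC[C@](C)(Cl)[C@@H](Br)C1 | intermediate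
6 | 2-[(1S,3S,4S)-3-bromo-4-chloro-4-methylcyclohexyl]prop-2-en-1-ol | OCC(=C)[C@H]1CC[C@](C)(Cl)[C@@H](Br)C1 | intermediate
7 | 2-methylbut-3-en-2-ol | CC(C)(O)C=C | starting material
8 | triethyl[(2-methylbut-3-en-2-yl)oxy]silane | CC[Si](CC)(CC)OC(C)(C)C=C | intermediate
9 | 2-methyl-2-(triethylsilyloxy)propanal | CC[Si](CC)(CC)OC(C)(C)C=O | intermediate
10 | (E)-2-methyl-2-(triethylsilyloxy)propanal oxime | CC[Si](CC)(CC)OC(C)(C)/C=N/O | intermediate
11 | (Z)-N-hydroxy-2-methyl-2-(triethylsilyloxy)propanimidoyl chloride | CC[Si](CC)(CC)OC(C)(C)/C(Cl)=N/O | intermediate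
12 | 2-methyl-2-(triethylsilyloxy)propanenitrile oxide | CC[Si](CC)(CC)OC(C)(C)C#[N+][O-] | intermediate
13 | [(5S)-5-[(1S,3S,4S)-3-bromo-4-chloro-4-methylcyclohexyl]-3-[2-(triethylsilyloxy)propan-2-yl]-4,5-dihydro-1,2-oxazol-5-yl]methanol | OC[C@]1(CC(C(C)(C)O[Si](CC)(CC)CC)=NO1)[C@H]2CC[C@](C)(Cl)[C@@H](Br)C2 | intermediate
14 | (5S)-5-[(1S,3S,4S)-3-bromo-4-chloro-4-methylcyclohexyl]-5,6-dihydroxy-2-methyl-2-(triethylsilyloxy)hexan-3-one | OC[C@](O)(CC(=O)C(C)(C)O[Si](CC)(CC)CC)[C@H]1CC[C@](C)(Cl)[C@@H](Br)C1 | intermediate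
15 | (5S)-5-[(1S,3S,4S)-3-bromo-4-chloro-4-methylcyclohexyl]-2,5,6-trihydroxy-2-methylhexan-3-one (may rest partly as a cyclic hemiketal) | OC[C@](O)(CC(=O)C(C)(C)O)[C@H]1CC[C@](C)(Cl)[C@@H](Br)C1 | intermediate
16 | (3S)-3-[(1S,3S,4S)-3-bromo-4-chloro-4-methylcyclohexyl]-2,3-dihydroxy-6,6-dimethyloxan-5-one, both C2 anomers | OC1OC(C)(C)C(=O)C[C@]1(O)[C@H]1CC[C@](C)(Cl)[C@@H](Br)C1 | intermediate
17 | (3S)-3-[(1S,3S,4S)-3-bromo-4-chloro-4-methylcyclohexyl]-3-hydroxy-6,6-dimethyloxane-2,5-dione | O=C1OC(C)(C)C(=O)C[C@]1(O)[C@H]1CC[C@](C)(Cl)[C@@H](Br)C1 | intermediate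
18 | (3S)-3-[(1S,3S,4S)-3-bromo-4-chloro-4-methylcyclohexyl]-6,6-dimethyl-3-(triethylsilyloxy)oxane-2,5-dione | O=C1OC(C)(C)C(=O)C[C@]1(O[Si](CC)(CC)CC)[C@H]1CC[C@](C)(Cl)[C@@H](Br)C1 | intermediate
19 | (3R)-5-bromo-3-[(1S,3S,4S)-3-bromo-4-chloro-4-methylcyclohexyl]-6,6-dimethyl-3-(triethylsilyloxy)-3,6-dihydro-2H-pyran-2-one | O=C1OC(C)(C)C(Br)=C[C@]1(O[Si](CC)(CC)CC)[C@H]1CC[C@](C)(Cl)[C@@H](Br)C1 | intermediate
20 | (3S,5R)-5-bromo-3-[(1S,3S,4S)-3-bromo-4-chloro-4-methylcyclohexyl]-6,6-dimethyl-3-(triethylsilyloxy)oxan-2-one | O=C1OC(C)(C)[C@H](Br)C[C@]1(O[Si](CC)(CC)CC)[C@H]1CC[C@](C)(Cl)[C@@H](Br)C1 | intermediate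
21 | [[(3S,5R)-5-bromo-3-[(1S,3S,4S)-3-bromo-4-chloro-4-methylcyclohexyl]-6,6-dimethyl-2-methylideneoxan-3-yl]oxy]triethylsilane | C=C1OC(C)(C)[C@H](Br)C[C@]1(O[Si](CC)(CC)CC)[C@H]1CC[C@](C)(Cl)[C@@H](Br)C1 | intermediate
22 | (3S,5R)-5-bromo-3-[(1S,3S,4S)-3-bromo-4-chloro-4-methylcyclohexyl]-6,6-dimethyl-2-methylideneoxan-3-ol | C=C1OC(C)(C)[C@H](Br)C[C@]1(O)[C@H]1CC[C@](C)(Cl)[C@@H](Br)C1 | target

Total step count: 14. Longest linear sequence: 11 steps (steps 1–4 and 8–14; steps 5–7 make the dipole precursor).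

Steps most likely to fail

Step 3. The bromonium ion may be captured by chloride at its secondary carbon (the trans-diaxial pathway, returning a tertiary bromide/secondary chloride) or may lose a proton, instead of undergoing Markovnikov capture. The fallback sets out from 1 and returns at 5: 1 is treated with Bu4NBrCl2 in CH2Cl2 at −78 °C, so that the halogen positions are fixed by Markovnikov anti addition to the ring alkene and not by a bromine shift. Bromonium ions on both ring faces should be opened by chloride at the tertiary carbon, giving 5 together with its trans-diaxial diastereomer (1R,2R,4S)-2-bromo-1-chloro-1-methyl-4-(prop-1-en-2-yl)cyclohexane F1, which is expected to predominate and is removed by chromatography; this trades material for certainty of halogen regiochemistry.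

Step 8. Face discrimination may be poor at the hindered 2-substituted allylic alcohol, or dimerisation of the nitrile oxide may outrun the cycloaddition. The fallback sets out from 6 and returns at 15; the carbinol configuration then comes from an epoxidation and the C4–C5 bond from acyl-anion alkylation. Sharpless asymmetric epoxidation of 6 (Ti(OiPr)4, diethyl (R,R)-tartrate, t-BuOOH, CH2Cl2, −20 °C) should give [(2S)-2-[(1S,3S,4S)-3-bromo-4-chloro-4-methylcyclohexyl]oxiran-2-yl]methanol F2. 2-(1,3-Dithian-2-yl)propan-2-ol F3, made from 1,3-dithiane, n-BuLi and acetone, is doubly lithiated (n-BuLi, THF, −30 °C) and should open F2 at its CH2 terminus to give (2S)-2-[(1S,3S,4S)-3-bromo-4-chloro-4-methylcyclohexyl]-3-[2-(2-hydroxypropan-2-yl)-1,3-dithian-2-yl]propane-1,2-diol F4. MeI and CaCO3 in aqueous MeCN then hydrolyse the dithiane to 15.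

Step 12. The hindered ketone may resist activation, or base may trigger β-elimination of the silyloxy group next to the developing unsaturation. The fallback sets out from 18 and returns at 19 and avoids both the halophosphonium reagent and any enolate. Tf2O with 2,6-di-tert-butyl-4-methylpyridine (CH2Cl2, 0 °C) should convert 18 into the enol triflate (3R)-3-[(1S,3S,4S)-3-bromo-4-chloro-4-methylcyclohexyl]-6,6-dimethyl-2-oxo-3-(triethylsilyloxy)-3,6-dihydro-2H-pyran-5-yl trifluoromethanesulfonate F5. Ruthenium-catalysed triflate–bromide exchange ([Cp*Ru(MeCN)3]OTf, LiBr, THF, 70 °C) then gives 19.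

Further compounds
F1 | step 3 | (1R,2R,4S)-2-bromo-1-chloro-1-methyl-4-(prop-1-en-2-yl)cyclohexane | CC(=C)[C@H]1CC[C@@](C)(Cl)[C@H](Br)C1
F2 | step 8 | [(2S)-2-[(1S,3S,4S)-3-bromo-4-chloro-4-methylcyclohexyl]oxiran-2-yl]methanol | OC[C@]1(CO1)[C@H]2CC[C@](C)(Cl)[C@@H](Br)C2
F3 | step 8 | 2-(1,3-dithian-2-yl)propan-2-ol | CC(C)(O)C1SCCCS1
F4 | step 8 | (2S)-2-[(1S,3S,4S)-3-bromo-4-chloro-4-methylcyclohexyl]-3-[2-(2-hydroxypropan-2-yl)-1,3-dithian-2-yl]propane-1,2-diol | OC[C@](O)(CC1(SCCCS1)C(C)(C)O)[C@H]1CC[C@](C)(Cl)[C@@H](Br)C1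
F5 | step 12 | (3R)-3-[(1S,3S,4S)-3-bromo-4-chloro-4-methylcyclohexyl]-6,6-dimethyl-2-oxo-3-(triethylsilyloxy)-3,6-dihydro-2H-pyran-5-yl trifluoromethanesulfonate | O=C1OC(C)(C)C(OS(=O)(=O)C(F)(F)F)=C[C@]1(O[Si](CC)(CC)CC)[C@H]1CC[C@](C)(Cl)[C@@H](Br)C1
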